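The target is a 4→6 dimer of one 7,8-dioxygenated 2,3-cis-flavan-3,4-diol, so everything rests on one monomer and on how its ring C is made. The key step is an enantioselective oxa-Povarov annulation: an O-aryl oxocarbenium ion, whose cationic 2-oxadiene spans O1=C2 and the C8a=C4a bond of the pyrogallol ring A, takes up a Z-enediol diether and thereby forges the C2–C3 and C4–C4a bonds of ring C in one operation, setting C2 and C3; the same monomer supplies both flavan units. Its precursor is an open-chain mixed aryl benzyl acetal. Biomimetic acid-induced self-condensation (C4 of one monomer to C6 of the next) and hydrogenolysis complete the synthesis.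

Key step: step 6

Assumption: flavan-4-yl cations of the 2,3-cis series are captured anti to the C3 oxygen by oxygen and carbon nucleophiles alike, so C4 of both units is fixed in step 7 whatever its configuration after step 6.

Step 1
Reactants: 1 2,3-bis(benzyloxy)benzaldehyde
Product: 3 2,3-bis(benzyloxy)phenol, via aryl formate 2 (not isolated)
Conditions: mCPBA (1.3 equiv), CH2Cl2, 0 °C to rt; then K2CO3 (0.1 equiv), MeOH, rt
Reagents that add atoms: mCPBA, OOC(=O)c1cccc(Cl)c1
Why: Baeyer–Villiger oxidation of an electron-rich ortho-alkoxybenzaldehyde should proceed with aryl migration to the formate, which carbonate-catalysed methanolysis converts into the phenol; no stereocenter is formed.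

Step 2
Reactants: 4 3,4-bis(benzyloxy)benzaldehyde
Product: 5 1,2-bis(benzyloxy)-4-[bis(benzyloxy)methyl]benzene (dibenzyl acetal of 4)
Conditions: BnOTMS (2.2 equiv), TMSOTf (5 mol%), CH2Cl2, −78 °C; pyridine quench
Reagents that add atoms: benzyloxytrimethylsilane, C[Si](C)(C)OCc1ccccc1
Why: Noyori acetalization, in which the silyl triflate activates the aldehyde and two silyl ether molecules deliver the acetal, driven by formation of hexamethyldisiloxane; no stereocenter is formed.

Step 3
Reactants: 5 dibenzyl acetal; 3 2,3-bis(benzyloxy)phenol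
Product: 7 1,2-bis(benzyloxy)-3-{(benzyloxy)[3,4-bis(benzyloxy)phenyl]methoxy}benzene (racemic mixed aryl benzyl acetal), via α-chloro ether 6 (not isolated)
Conditions: AcCl (1.05 equiv), ZnBr2 (1 mol%), CH2Cl2, 0 °C; then 3, iPr2NEt (1.5 equiv), −40 to 0 °C; chromatography on Et3N-deactivated silica
Reagents that add atoms: none
Why: Zinc-bromide-catalysed exchange of one acetal benzyloxy group for chloride gives the α-chloro ether, which O-alkylates the phenol in an SN1-like Williamson etherification; the acetal carbon forms racemic and is planarized in step 6.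

Step 4
Reactants: 8 2-(benzyloxy)acetaldehyde
Product: 9 1,1,2-tris(benzyloxy)ethane
Conditions: BnOTMS (2.2 equiv), TMSOTf (5 mol%), CH2Cl2, −78 °C; pyridine quench
Reagents that add atoms: benzyloxytrimethylsilane, C[Si](C)(C)OCc1ccccc1
Why: Noyori acetalization as in step 2; no stereocenter is formed.

Step 5
Reactants: 9 1,1,2-tris(benzyloxy)ethane
Product: 10 (Z)-1,2-bis(benzyloxy)ethene
Conditions: TMSOTf (1.2 equiv), iPr2NEt (1.5 equiv), CH2Cl2, −20 °C to rt; chromatography on basic alumina
Reagents that add atoms: none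
Why: Gassman-type elimination, in which the silyl triflate ionizes the acetal and the hindered amine deprotonates the α-carbon of the oxocarbenium ion; the Z isomer is expected to predominate (cis effect of 1,2-dialkoxyethenes) and is separated from any E isomer.

Step 6
Reactants: 7 mixed aryl benzyl acetal; 10 (Z)-1,2-bis(benzyloxy)ethene
Product: 13 (2R,3R,4R)-3,4,7,8-tetrakis(benzyloxy)-2-[3,4-bis(benzyloxy)phenyl]chromane (all-cis), via O-aryl oxocarbenium ion 11 (not isolated), via carboxonium ion 12 (not isolated)
Conditions: 3,3'-bis(2,4,6-triisopropylphenyl)-1,1'-binaphthalene-2,2'-diyl N-triflylphosphoramide (10 mol%, antipode selected for the 2R series), 10 (3 equiv), 4 Å MS, toluene, −78 °C; Et3N quench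
Reagents that add atoms: none
Why: Proposed new method: the chiral acid should ionize the mixed acetal at the more basic benzylic oxygen to give the E-configured O-aryl oxocarbenium ion 11 paired with the chiral phosphoramide anion, the enediol ether then adds through its C3 to C2 (Prins-type) to give carboxonium ion 12, and the ring A carbon ortho to the ether oxygen and para to the C7 benzyloxy group closes ring C on C4 and returns the proton to the catalyst. The closest known reaction types are the SnCl4-promoted oxa-Povarov reaction of aryl mixed acetals with alkenes and the chiral-phosphoric-acid-catalysed aza-Povarov reaction of enol ethers, and the enantioselective ion-pair-controlled oxa variant is the untested part. Ring C (the dihydropyran) is closed as a formal inverse-electron-demand [4+2] annulation whose second bond forms by a 6-exo-trig Friedel–Crafts attack on the carboxonium carbon. C2 is set by the chiral anion, which must direct attack to the Si face of the oxocarbenium carbon to give 2R; C3 follows from endo approach of the Z-enediol ether, which places the C3 oxygen cis to the aryl group at C2; C4 arises cis from the suprafacial addition and is not relied upon, because step 7 resets it. The step needs loss of benzyl alcohol in preference to the phenol, which protonation of the more basic alkyl oxygen should favour, and regioselective closure, which the substrate secures because the other ortho position of ring A carries a benzyloxy group.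

Step 7
Reactants: 13 all-cis monomer (two molecules)
Product: 16 (2R,3R,4S)-3,4,7,8-tetrakis(benzyloxy)-2-[3,4-bis(benzyloxy)phenyl]-6-{(2R,3R,4R)-3,7,8-tris(benzyloxy)-2-[3,4-bis(benzyloxy)phenyl]chroman-4-yl}chromane, via flavan-4-yl cation 14 (not isolated), via 4β-benzyl ether epimer 15 (not isolated)
Conditions: TMSOTf (0.2 equiv), CH2Cl2 (0.3 M), −40 to −20 °C; Et3N quench at partial conversion, recovered monomer recycled
Reagents that add atoms: none
Why: Biomimetic Friedel–Crafts self-condensation, in which the acid ionizes the benzylic C4–O bond to cation 14 (stabilized through the C7 oxygen), reversible return of benzyl alcohol anti to the axial C3 benzyloxy group converts the monomer into the 3,4-trans ether 15, and C6 of ring A of a second molecule (para to O1, ortho to C7–O) attacks the cation on the same anti face to set the 4β interflavan bond; the upper C4 is R by the CIP rules here only because the benzyl groups change the priority order, and it is the same geometry that is 4S in 17.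

Step 8
Reactants: 16 undeca-O-benzyl dimer
Product: 17 (2R,3R,4S)-2-(3,4-dihydroxyphenyl)-6-[(2R,3R,4S)-2-(3,4-dihydroxyphenyl)-3,7,8-trihydroxychroman-4-yl]chromane-3,4,7,8-tetrol (target)
Conditions: H2 (1 atm), Pd(OH)2/C (20 wt%), THF/MeOH/H2O (10:10:1), rt; filtration under argon, lyophilization
Reagents that add atoms: none
Why: Hydrogenolysis of all eleven benzyl ethers under neutral conditions, where O–CH2Ph cleavage should be faster than cleavage of the secondary C4–O bond on the 5-deoxy ring A; no stereocenter is touched.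

Compound list
1 | 2,3-bis(benzyloxy)benzaldehyde | O=Cc1cccc(OCc2ccccc2)c1OCc1ccccc1 | starting material
2 | 2,3-bis(benzyloxy)phenyl formate | O=COc1cccc(OCc2ccccc2)c1OCc1ccccc1 | intermediate
3 | 2,3-bis(benzyloxy)phenol | Oc1cccc(OCc2ccccc2)c1OCc1ccccc1 | intermediate
4 | 3,4-bis(benzyloxy)benzaldehyde | O=Cc1ccc(OCc2ccccc2)c(OCc2ccccc2)c1 | starting material
5 | 1,2-bis(benzyloxy)-4-[bis(benzyloxy)methyl]benzene | C(OCc1ccccc1)(OCc1ccccc1)c1ccc(OCc2ccccc2)c(OCc2ccccc2)c1 | intermediate
6 | 1,2-bis(benzyloxy)-4-[(benzyloxy)chloromethyl]benzene (racemic) | ClC(OCc1ccccc1)c1ccc(OCc2ccccc2)c(OCc2ccccc2)c1 | intermediate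
7 | 1,2-bis(benzyloxy)-3-{(benzyloxy)[3,4-bis(benzyloxy)phenyl]methoxy}benzene (racemic) | c1ccc(OC(OCc2ccccc2)c2ccc(OCc3ccccc3)c(OCc3ccccc3)c2)c(OCc2ccccc2)c1OCc1ccccc1 | intermediate
8 | 2-(benzyloxy)acetaldehyde | O=CCOCc1ccccc1 | starting material
9 | 1,1,2-tris(benzyloxy)ethane | C(OCc1ccccc1)(OCc1ccccc1)COCc1ccccc1 | intermediate
10 | (Z)-1,2-bis(benzyloxy)ethene | C(c1ccccc1)O/C=C\OCc1ccccc1 | intermediate
11 | (E)-[2,3-bis(benzyloxy)phenyl][3,4-bis(benzyloxy)benzylidene]oxonium ion | c1ccccc1COc1c(OCc2ccccc2)cccc1/[O+]=C/c1ccc(OCc2ccccc2)c(OCc2ccccc2)c1 | intermediate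
12 | benzyl{(2S,3R)-2-(benzyloxy)-3-[2,3-bis(benzyloxy)phenoxy]-3-[3,4-bis(benzyloxy)phenyl]propylidene}oxonium ion | c1ccc(O[C@H](c2ccc(OCc3ccccc3)c(OCc3ccccc3)c2)[C@H](OCc2ccccc2)C=[O+]Cc2ccccc2)c(OCc2ccccc2)c1OCc1ccccc1 | intermediate
13 | (2R,3R,4R)-3,4,7,8-tetrakis(benzyloxy)-2-[3,4-bis(benzyloxy)phenyl]chromane (2,3-cis-3,4-cis) | c1cc2c(c(OCc5ccccc5)c1OCc5ccccc5)O[C@H](c1ccc(OCc5ccccc5)c(OCc5ccccc5)c1)[C@H](OCc5ccccc5)[C@@H]2OCc5ccccc5 | intermediate
14 | (2R,3R)-3,7,8-tris(benzyloxy)-2-[3,4-bis(benzyloxy)phenyl]chroman-4-ylium ion | c1cc2c(c(OCc5ccccc5)c1OCc5ccccc5)O[C@H](c1ccc(OCc5ccccc5)c(OCc5ccccc5)c1)[C@H](OCc5ccccc5)[CH+]2 | intermediate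
15 | (2R,3R,4S)-3,4,7,8-tetrakis(benzyloxy)-2-[3,4-bis(benzyloxy)phenyl]chromane (2,3-cis-3,4-trans) | c1cc2c(c(OCc5ccccc5)c1OCc5ccccc5)O[C@H](c1ccc(OCc5ccccc5)c(OCc5ccccc5)c1)[C@H](OCc5ccccc5)[C@H]2OCc5ccccc5 | intermediate
16 | (2R,3R,4S)-3,4,7,8-tetrakis(benzyloxy)-2-[3,4-bis(benzyloxy)phenyl]-6-{(2R,3R,4R)-3,7,8-tris(benzyloxy)-2-[3,4-bis(benzyloxy)phenyl]chroman-4-yl}chromane (both units 2,3-cis-3,4-trans) | O(Cc5ccccc5)c1ccc([C@H]2Oc3c(ccc(OCc5ccccc5)c3OCc5ccccc5)[C@H](c3cc4c(c(OCc5ccccc5)c3OCc5ccccc5)O[C@H](c3ccc(OCc5ccccc5)c(OCc5ccccc5)c3)[C@H](OCc5ccccc5)[C@H]4OCc5ccccc5)[C@H]2OCc5ccccc5)cc1OCc5ccccc5 | intermediate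
17 | (2R,3R,4S)-2-(3,4-dihydroxyphenyl)-6-[(2R,3R,4S)-2-(3,4-dihydroxyphenyl)-3,7,8-trihydroxychroman-4-yl]chromane-3,4,7,8-tetrol | Oc1ccc([C@H]2Oc3c(ccc(O)c3O)[C@H](c3cc4c(c(O)c3O)O[C@H](c3ccc(O)c(O)c3)[C@H](O)[C@H]4O)[C@H]2O)cc1O | target

Total step count: 8. Longest linear sequence: 5 steps (steps 1, 3, 6, 7, 8).

Steps most likely to fail

Step 6 (Proposed new method). What may go wrong is poor facial discrimination of the oxocarbenium ion by the chiral anion, exo approach leading to the 2,3-trans series, loss of the phenol instead of benzyl alcohol on ionization, or acid-induced oligomerization of the enol ether. The fallback uses known chemistry and sets out from 7 and 10: the established stoichiometric oxa-Povarov conditions (SnCl4, 1.1 equiv, CH2Cl2, −78 °C) should give the all-cis monomer as a racemate, that is 13 together with its enantiomer (2S,3S,4S)-3,4,7,8-tetrakis(benzyloxy)-2-[3,4-bis(benzyloxy)phenyl]chromane F1. Preparative chromatography on amylose tris(3,5-dimethylphenylcarbamate) would separate the two, and the route is rejoined at 13.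

Step 7. What may go wrong is condensation running on beyond the dimer, because the product is again both nucleophile and latent electrophile, and arylation through positions other than C6 of ring A. The fallback sets out from 13 and separates the two roles. One portion is treated with benzyl mercaptan and BF3·OEt2 (CH2Cl2, −40 °C) to give the thioether (2R,3S,4S)-4-(benzylsulfanyl)-3,7,8-tris(benzyloxy)-2-[3,4-bis(benzyloxy)phenyl]chromane F2. The other portion is equilibrated with benzyl alcohol and catalytic camphorsulfonic acid (CH2Cl2, 0 °C) and isolated as 15. F2 is then ionized with the thiophilic salt AgBF4 (THF, 0 °C) in the presence of 2,6-di-tert-butyl-4-methylpyridine and an excess of 15; only the C4–S bond is activated, so neither the nucleophile nor the product should re-enter as an electrophile. The route is rejoined at 16.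

Step 8. What may go wrong is hydrogenolytic loss of the benzylic C4 oxygen of the terminal unit while it still stands as a dibenzylic ether. The fallback sets out from 16 and removes that ether first by solvolysis (catalytic TsOH, THF/H2O, 0 °C, dilute), in which water captures the cation anti to the C3 oxygen, to give the free alcohol (2R,3R,4S)-3,7,8-tris(benzyloxy)-2-[3,4-bis(benzyloxy)phenyl]-6-{(2R,3R,4R)-3,7,8-tris(benzyloxy)-2-[3,4-bis(benzyloxy)phenyl]chroman-4-yl}chroman-4-ol F3. A free benzylic alcohol is cleaved far more slowly than its benzyl ether, so hydrogenolysis of F3 (H2, Pd/C, EtOAc/MeOH, rt) should then stop at the phenol stage, and the route is rejoined at 17.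

Further compounds
F1 | step 6 | (2S,3S,4S)-3,4,7,8-tetrakis(benzyloxy)-2-[3,4-bis(benzyloxy)phenyl]chromane | c1cc2c(c(OCc5ccccc5)c1OCc5ccccc5)O[C@@H](c1ccc(OCc5ccccc5)c(OCc5ccccc5)c1)[C@@H](OCc5ccccc5)[C@H]2OCc5ccccc5
F2 | step 7 | (2R,3S,4S)-4-(benzylsulfanyl)-3,7,8-tris(benzyloxy)-2-[3,4-bis(benzyloxy)phenyl]chromane | c1cc2c(c(OCc5ccccc5)c1OCc5ccccc5)O[C@H](c1ccc(OCc5ccccc5)c(OCc5ccccc5)c1)[C@H](OCc5ccccc5)[C@H]2SCc5ccccc5
F3 | step 8 | (2R,3R,4S)-3,7,8-tris(benzyloxy)-2-[3,4-bis(benzyloxy)phenyl]-6-{(2R,3R,4R)-3,7,8-tris(benzyloxy)-2-[3,4-bis(benzyloxy)phenyl]chroman-4-yl}chroman-4-ol | O(Cc5ccccc5)c1ccc([C@H]2Oc3c(ccc(OCc5ccccc5)c3OCc5ccccc5)[C@H](c3cc4c(c(OCc5ccccc5)c3OCc5ccccc5)O[C@H](c3ccc(OCc5ccccc5)c(OCc5ccccc5)c3)[C@H](OCc5ccccc5)[C@H]4O)[C@H]2OCc5ccccc5)cc1OCc5ccccc5
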